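**Plan**

- Retrosynthesis: the three benzyl ethers come off last; before that the O1–C2 bond of the tetrahydrofuran is cut (ring C para-quinone methide plus C5–OH), then the C5–C5′ biaryl bond (Suzuki), then the tetralin C1–ring E bond (Friedel–Crafts), then both benzylic C–C bonds of each C4 backbone, back to (S)-malate.
- Forward: one bromo-allyloxy benzyl bromide is joined to diethyl (S)-malate and taken to a dioxolanone that serves both halves; a second benzylation (isovanillyl or vanillyl type) and LiAlH4 give two dibenzylbutanetriols.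
- Ring order: tetralin first (the ring D phenol is oxidised and acid steers the methide to ring E), then the biaryl coupling, then the tetrahydrofuran as the last ring.
- Enabling feature: C2 is the benzylic carbon para to the ring C hydroxyl and is separated from the C5 oxygen only by C3 and C4, so oxidising that one phenol makes C2 electrophilic exactly where a five-membered ether can close.
- Stereochemistry: tetrahydrofuran C3/C4 and tetralin C2/C3 come from (S)-malic acid (anti Frater–Seebach alkylation, then dioxolanone alkylation with retention); tetralin C1 and tetrahydrofuran C2 are set by substrate control in the two cyclisations.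

Key step: step 19

Assumption: 5-bromovanillin, diethyl (S)-malate and the benzyl alcohols 9 and 13 are bought; the biaryl axis carries one ortho oxygen per ring, rotates freely and is not a stereo element.

Numbering: tetrahydrofuran O1, C2 (ring C), C3 (CH2OH), C4 (OH and ring A benzyl), C5; tetralin C1 (ring D), C2 (CH2OH), C3 (OH, CH2OH), C4, benzo ring = ring E; ring A is the isovanillyl ring.

**Route**

Step 1
Reactants: 1 5-bromovanillin
Product: 2 4-(allyloxy)-3-bromo-5-methoxybenzaldehyde
Conditions: allyl bromide, K2CO3, DMF, 50 °C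
Reagents that add atoms: allyl bromide, C=CCBr
Why: Williamson etherification of the phenoxide; the allyl ether should survive amide bases, acid acetalisation and LiAlH4 and later leaves under neutral zerovalent-palladium catalysis without touching aryl bromide or benzyl ethers.

Step 2
Reactants: 2 allyl-protected bromo aldehyde
Product: 3 [4-(allyloxy)-3-bromo-5-methoxyphenyl]methanol
Conditions: NaBH4, MeOH, 0 °C
Reagents that add atoms: none
Why: Borohydride reduction of an aromatic aldehyde, which leaves the aryl bromide and the allyl ether untouched.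

Step 3
Reactants: 3 benzylic alcohol
Product: 4 4-(allyloxy)-3-bromo-5-methoxybenzyl bromide
Conditions: PBr3, CH2Cl2, 0 °C
Reagents that add atoms: phosphorus tribromide, BrP(Br)Br
Why: Conversion of a benzylic alcohol into the bromide through its phosphite ester and SN2 displacement by bromide, routine for electron-rich benzyl alcohols at low temperature.

Step 4
Reactants: 5 diethyl (S)-malate; 4 benzyl bromide
Product: 6 diethyl (2S,3R)-3-[4-(allyloxy)-3-bromo-5-methoxybenzyl]-2-hydroxysuccinate
Conditions: LiN(SiMe3)2 (2.2 equiv), THF, −78 → −20 °C; then 4, −78 → 0 °C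
Reagents that add atoms: none
Why: Frater–Seebach alkylation, in which the chelated dilithium alkoxide–enolate of the β-hydroxy ester should be benzylated anti to the alkoxide, giving the (2S,3R) product and fixing the later tetrahydrofuran C3 and tetralin C2 relative to the malate carbinol.

Step 5
Reactants: 6 benzylated malate diester
Product: 7 (2S,3R)-3-[4-(allyloxy)-3-bromo-5-methoxybenzyl]-2-hydroxysuccinic acid
Conditions: KOH, EtOH/H2O, rt; then HCl
Reagents that add atoms: potassium hydroxide, [K+].[OH-]
Why: Saponification of both ethyl esters by acyl–oxygen cleavage, after which the dicarboxylate is not expected to epimerise at C3 or to lose water under these mild conditions.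

Step 6
Reactants: 7 benzylated malic acid
Product: 8 (2R)-3-[4-(allyloxy)-3-bromo-5-methoxyphenyl]-2-[(2S,4S)-2-tert-butyl-5-oxo-1,3-dioxolan-4-yl]propanoic acid
Conditions: t-BuCHO, TsOH·H2O (cat.), H2SO4 (cat.), pentane/CH2Cl2, reflux, Dean–Stark
Reagents that add atoms: pivalaldehyde, CC(C)(C)C=O
Why: Acid-catalysed acetalisation of the α-hydroxy acid to the five-membered dioxolanone (Seebach self-regeneration of stereocentres), preferred over the six-membered dioxanone of the β-hydroxy acid; the new acetal centre should form cis to the side chain (S) under thermodynamic control, with crystallisation removing the minor isomers.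

Step 7
Reactants: 9 3-(benzyloxy)-4-methoxybenzyl alcohol
Product: 10 3-(benzyloxy)-4-methoxybenzyl bromide
Conditions: PBr3, Et2O, 0 °C
Reagents that add atoms: phosphorus tribromide, BrP(Br)Br
Why: Phosphite-mediated SN2 bromination of a benzylic alcohol under conditions that leave the aryl benzyl ether intact.

Step 8
Reactants: 8 dioxolanone acid; 10 isovanillyl-type bromide
Product: 11 (2R)-3-[4-(allyloxy)-3-bromo-5-methoxyphenyl]-2-{(2S,4S)-4-[3-(benzyloxy)-4-methoxybenzyl]-2-tert-butyl-5-oxo-1,3-dioxolan-4-yl}propanoic acid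
Conditions: LiN(SiMe3)2 (2.2 equiv), THF, −78 °C; then 10, −78 → −30 °C
Reagents that add atoms: none
Why: Seebach alkylation of the dioxolanone enolate (formed beside the lithium carboxylate), in which the benzyl bromide should enter anti to the tert-butyl group, so that benzyl replaces hydrogen with retention and the quaternary carbinol, the later tetrahydrofuran C4, is set as S.

Step 9
Reactants: 11 alkylated dioxolanone acid
Product: 12 (2S,3S)-3-[4-(allyloxy)-3-bromo-5-methoxybenzyl]-2-[3-(benzyloxy)-4-methoxybenzyl]butane-1,2,4-triol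
Conditions: LiAlH4, THF, 0 °C → rt
Reagents that add atoms: none
Why: Hydride reduction of the carboxylic acid and of the dioxolanone (an acylal-type ester) to two primary alcohols with release of the tertiary hydroxyl as the acetal collapses; no stereocentre is touched and the aryl bromide is expected to survive at room temperature.

Step 10
Reactants: 13 4-(benzyloxy)-3-methoxybenzyl alcohol
Product: 14 4-(benzyloxy)-3-methoxybenzyl bromide
Conditions: PBr3, Et2O, 0 °C
Reagents that add atoms: phosphorus tribromide, BrP(Br)Br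
Why: Phosphite-mediated SN2 bromination of a benzylic alcohol, as in step 7.

Step 11
Reactants: 8 dioxolanone acid; 14 vanillyl-type bromide
Product: 15 (2R)-3-[4-(allyloxy)-3-bromo-5-methoxyphenyl]-2-{(2S,4S)-4-[4-(benzyloxy)-3-methoxybenzyl]-2-tert-butyl-5-oxo-1,3-dioxolan-4-yl}propanoic acid
Conditions: LiN(SiMe3)2 (2.2 equiv), THF, −78 °C; then 14, −78 → −30 °C
Reagents that add atoms: none
Why: Seebach dioxolanone enolate alkylation anti to the tert-butyl group, which should set the quaternary carbinol, the later tetralin C3, as S with retention.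

Step 12
Reactants: 15 alkylated dioxolanone acid
Product: 16 (2S,3S)-3-[4-(allyloxy)-3-bromo-5-methoxybenzyl]-2-[4-(benzyloxy)-3-methoxybenzyl]butane-1,2,4-triol
Conditions: LiAlH4, THF, 0 °C → rt
Reagents that add atoms: none
Why: Hydride reduction of the acid and the dioxolanone to the triol, as in step 9, without change at either stereocentre.

Step 13
Reactants: 16 allyl-protected bromo triol of the ring D half
Product: 17 (2S,3S)-2-[4-(benzyloxy)-3-methoxybenzyl]-3-(3-bromo-4-hydroxy-5-methoxybenzyl)butane-1,2,4-triol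
Conditions: Pd(PPh3)4 (cat.), morpholine, THF, rt
Reagents that add atoms: none
Why: Tsuji–Trost-type deallylation, in which zerovalent palladium ionises the aryl allyl ether to a π-allyl complex that morpholine intercepts, while oxidative addition into the electron-rich aryl bromide is too slow at room temperature to interfere.

Step 14
Reactants: 17 bromophenol triol
Product: 19 (1S,2S,3S)-7-(benzyloxy)-1-(3-bromo-4-hydroxy-5-methoxyphenyl)-2,3-bis(hydroxymethyl)-6-methoxy-1,2,3,4-tetrahydronaphthalen-3-ol, via bromo-tetrahydrofuran 18 (not isolated)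
Conditions: DDQ (1.0 equiv), 1,4-dioxane/CH2Cl2, rt; then CF3CO2H, rt
Reagents that add atoms: none
Why: DDQ dehydrogenates the only free 4-alkylphenol to its para-quinone methide, which should first close to tetrahydrofuran 18 by 5-exo attack of the primary hydroxyl, and acid then reopens this para-hydroxybenzylic ether so that ring E attacks the cation para to its methoxy group in an irreversible six-membered Friedel–Crafts cyclisation (the olivil-to-cycloolivil type isomerisation), the aryl group taking the pseudo-equatorial position trans to the C2 hydroxymethyl and so setting C1 as S.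

Step 15
Reactants: 19 tetralin bromophenol
Product: 20 (1S,2S,3S)-7-(benzyloxy)-1-[4-(benzyloxy)-3-bromo-5-methoxyphenyl]-2,3-bis(hydroxymethyl)-6-methoxy-1,2,3,4-tetrahydronaphthalen-3-ol
Conditions: BnBr, K2CO3, DMF, rt
Reagents that add atoms: benzyl bromide, BrCc1ccccc1
Why: Williamson benzylation that is selective for the phenol, because carbonate deprotonates the phenol but not the primary or tertiary alcohols.

Step 16
Reactants: 20 tetralin aryl bromide
Product: 21 (1S,2S,3S)-7-(benzyloxy)-1-[4-(benzyloxy)-3-methoxy-5-(4,4,5,5-tetramethyl-1,3,2-dioxaborolan-2-yl)phenyl]-2,3-bis(hydroxymethyl)-6-methoxy-1,2,3,4-tetrahydronaphthalen-3-ol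
Conditions: B2pin2, Pd(dppf)Cl2 (cat.), KOAc, 1,4-dioxane, 90 °C
Reagents that add atoms: bis(pinacolato)diboron, CC1(C)OB(OC1(C)C)B1OC(C)(C)C(C)(C)O1
Why: Miyaura borylation of the aryl bromide, which tolerates free hydroxyl groups and an ortho alkoxy substituent.

Step 17
Reactants: 21 tetralin boronate; 12 allyl-protected bromo triol of the ring C half
Product: 22 (2S,3S)-2-[3-(benzyloxy)-4-methoxybenzyl]-3-({6-(allyloxy)-2'-(benzyloxy)-5'-[(1S,2S,3S)-7-(benzyloxy)-3-hydroxy-2,3-bis(hydroxymethyl)-6-methoxy-1,2,3,4-tetrahydronaphthalen-1-yl]-3',5-dimethoxybiphenyl-3-yl}methyl)butane-1,2,4-triol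
Conditions: Pd(OAc)2 (cat.), SPhos, K3PO4, 1,4-dioxane/H2O, 80 °C
Reagents that add atoms: none
Why: Suzuki–Miyaura coupling forms the C5–C5′ biaryl bond with a dialkylbiarylphosphine suited to ortho-alkoxy partners and tolerant of free hydroxyls, and any allyl ether cleaved by zerovalent palladium converges on 23 in the next step.

Step 18
Reactants: 22 biaryl allyl ether
Product: 23 (2S,3S)-2-[3-(benzyloxy)-4-methoxybenzyl]-3-({2'-(benzyloxy)-5'-[(1S,2S,3S)-7-(benzyloxy)-3-hydroxy-2,3-bis(hydroxymethyl)-6-methoxy-1,2,3,4-tetrahydronaphthalen-1-yl]-6-hydroxy-3',5-dimethoxybiphenyl-3-yl}methyl)butane-1,2,4-triol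
Conditions: Pd(PPh3)4 (cat.), morpholine, THF, rt
Reagents that add atoms: none
Why: Palladium-catalysed deallylation through a π-allyl complex trapped by morpholine, which frees the ring C phenol alone because benzyl ethers are inert to zerovalent palladium.

Step 19
Reactants: 23 biaryl precursor with the ring C phenol free
Product: 25 (2S,3R,4S)-4-[3-(benzyloxy)-4-methoxybenzyl]-2-{2'-(benzyloxy)-5'-[(1S,2S,3S)-7-(benzyloxy)-3-hydroxy-2,3-bis(hydroxymethyl)-6-methoxy-1,2,3,4-tetrahydronaphthalen-1-yl]-6-hydroxy-3',5-dimethoxybiphenyl-3-yl}-3-(hydroxymethyl)tetrahydrofuran-4-ol, via para-quinone methide 24 (not isolated)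
Conditions: graphite anode, Pt cathode, undivided cell, constant potential at the foot of the phenol wave (about +0.8 V vs Ag/AgCl), stopped near 2 F mol−1, 2,6-lutidine, n-Bu4NBF4, MeCN/CH2Cl2, rt
Reagents that add atoms: none
Why: With lutidine as proton acceptor the ring C phenol, the only unprotected phenol and hence the most easily oxidised group, should lose two electrons at the carbon anode and a proton from C2 to give para-quinone methide 24, while lutidinium is reduced to dihydrogen at the cathode. The closest known chemistry is the anodic or DDQ-mediated generation of para-quinone methides from 4-alkylphenols and their intramolecular capture by an alcohol in dibenzylbutanediol lignans. The C5 hydroxyl adds to the exocyclic methide carbon in a 5-exo-trig conjugate addition and rearomatisation gives the 2-aryltetrahydrofuran, whereas the C3 hydroxymethyl and the C4 hydroxyl could only close oxetanes. C2 is set as S by the C3 and C4 centres: in the envelope transition state ring C lies pseudo-equatorial and trans to the C3 hydroxymethyl, which is also the more stable 2,3-trans arrangement. The step needs chemoselectivity (the benzyl-protected rings A, D and E should oxidise only at higher potential), O- over C-capture (the acid-free buffer, since attack by ring A would need a protonated methide) and protection against a second oxidation of the product phenol (charge limited to about 2 F mol−1).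

Step 20
Reactants: 25 tri-O-benzyl ether
Product: 26 (2S,3R,4S)-2-{2',6-dihydroxy-5'-[(1S,2S,3S)-3,7-dihydroxy-2,3-bis(hydroxymethyl)-6-methoxy-1,2,3,4-tetrahydronaphthalen-1-yl]-3',5-dimethoxybiphenyl-3-yl}-4-(3-hydroxy-4-methoxybenzyl)-3-(hydroxymethyl)tetrahydrofuran-4-ol (CNP0252244.1)
Conditions: H2 (1 atm), 10% Pd/C, EtOAc/MeOH, rt
Reagents that add atoms: none
Why: Hydrogenolysis of the three aryl benzyl ethers over palladium, expected to be much faster than cleavage of the cyclic benzylic C2–O1 ether if stopped after three equivalents of H2; no stereocentre is involved.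

**Compound list**

1 | 5-bromovanillin (3-bromo-4-hydroxy-5-methoxybenzaldehyde) | COc1cc(C=O)cc(Br)c1O | starting material
2 | 4-(allyloxy)-3-bromo-5-methoxybenzaldehyde | COc1cc(C=O)cc(Br)c1OCC=C | intermediate
3 | [4-(allyloxy)-3-bromo-5-methoxyphenyl]methanol | COc1cc(CO)cc(Br)c1OCC=C | intermediate
4 | 4-(allyloxy)-3-bromo-5-methoxybenzyl bromide | COc1cc(CBr)cc(Br)c1OCC=C | intermediate
5 | diethyl (S)-malate | CCOC(=O)C[C@H](O)C(=O)OCC | starting material
6 | diethyl (2S,3R)-3-[4-(allyloxy)-3-bromo-5-methoxybenzyl]-2-hydroxysuccinate | COc1cc(C[C@@H](C(=O)OCC)[C@H](O)C(=O)OCC)cc(Br)c1OCC=C | intermediate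
7 | (2S,3R)-3-[4-(allyloxy)-3-bromo-5-methoxybenzyl]-2-hydroxysuccinic acid | COc1cc(C[C@@H](C(O)=O)[C@H](O)C(O)=O)cc(Br)c1OCC=C | intermediate
8 | (2R)-3-[4-(allyloxy)-3-bromo-5-methoxyphenyl]-2-[(2S,4S)-2-tert-butyl-5-oxo-1,3-dioxolan-4-yl]propanoic acid (tert-butyl cis to the side chain) | COc1cc(C[C@@H](C(O)=O)[C@@H]2O[C@H](C(C)(C)C)OC2=O)cc(Br)c1OCC=C | intermediate
9 | 3-(benzyloxy)-4-methoxybenzyl alcohol | COc1ccc(CO)cc1OCc1ccccc1 | starting material
10 | 3-(benzyloxy)-4-methoxybenzyl bromide | COc1ccc(CBr)cc1OCc1ccccc1 | intermediate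
11 | (2R)-3-[4-(allyloxy)-3-bromo-5-methoxyphenyl]-2-{(2S,4S)-4-[3-(benzyloxy)-4-methoxybenzyl]-2-tert-butyl-5-oxo-1,3-dioxolan-4-yl}propanoic acid | COc1cc(C[C@@H](C(O)=O)[C@]2(Cc3ccc(OC)c(OCc4ccccc4)c3)O[C@H](C(C)(C)C)OC2=O)cc(Br)c1OCC=C | intermediate
12 | (2S,3S)-3-[4-(allyloxy)-3-bromo-5-methoxybenzyl]-2-[3-(benzyloxy)-4-methoxybenzyl]butane-1,2,4-triol | COc1cc(C[C@@H](CO)[C@](O)(CO)Cc2ccc(OC)c(OCc3ccccc3)c2)cc(Br)c1OCC=C | intermediate
13 | 4-(benzyloxy)-3-methoxybenzyl alcohol | COc1cc(CO)ccc1OCc1ccccc1 | starting material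
14 | 4-(benzyloxy)-3-methoxybenzyl bromide | COc1cc(CBr)ccc1OCc1ccccc1 | intermediate
15 | (2R)-3-[4-(allyloxy)-3-bromo-5-methoxyphenyl]-2-{(2S,4S)-4-[4-(benzyloxy)-3-methoxybenzyl]-2-tert-butyl-5-oxo-1,3-dioxolan-4-yl}propanoic acid | COc1cc(C[C@@H](C(O)=O)[C@]2(Cc3ccc(OCc4ccccc4)c(OC)c3)O[C@H](C(C)(C)C)OC2=O)cc(Br)c1OCC=C | intermediate
16 | (2S,3S)-3-[4-(allyloxy)-3-bromo-5-methoxybenzyl]-2-[4-(benzyloxy)-3-methoxybenzyl]butane-1,2,4-triol | COc1cc(C[C@@H](CO)[C@](O)(CO)Cc2ccc(OCc3ccccc3)c(OC)c2)cc(Br)c1OCC=C | intermediate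
17 | (2S,3S)-2-[4-(benzyloxy)-3-methoxybenzyl]-3-(3-bromo-4-hydroxy-5-methoxybenzyl)butane-1,2,4-triol | COc1cc(C[C@@H](CO)[C@](O)(CO)Cc2ccc(OCc3ccccc3)c(OC)c2)cc(Br)c1O | intermediate
18 | (2S,3R,4S)-4-[4-(benzyloxy)-3-methoxybenzyl]-2-(3-bromo-4-hydroxy-5-methoxyphenyl)-3-(hydroxymethyl)tetrahydrofuran-4-ol | COc1cc([C@H]2OC[C@](O)(Cc3ccc(OCc4ccccc4)c(OC)c3)[C@@H]2CO)cc(Br)c1O | intermediate
19 | (1S,2S,3S)-7-(benzyloxy)-1-(3-bromo-4-hydroxy-5-methoxyphenyl)-2,3-bis(hydroxymethyl)-6-methoxy-1,2,3,4-tetrahydronaphthalen-3-ol | COc1cc(cc(Br)c1O)[C@H]1c2cc(OCc3ccccc3)c(OC)cc2C[C@@](O)(CO)[C@@H]1CO | intermediate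
20 | (1S,2S,3S)-7-(benzyloxy)-1-[4-(benzyloxy)-3-bromo-5-methoxyphenyl]-2,3-bis(hydroxymethyl)-6-methoxy-1,2,3,4-tetrahydronaphthalen-3-ol | COc1cc(cc(Br)c1OCc1ccccc1)[C@H]1c2cc(OCc3ccccc3)c(OC)cc2C[C@@](O)(CO)[C@@H]1CO | intermediate
21 | (1S,2S,3S)-7-(benzyloxy)-1-[4-(benzyloxy)-3-methoxy-5-(4,4,5,5-tetramethyl-1,3,2-dioxaborolan-2-yl)phenyl]-2,3-bis(hydroxymethyl)-6-methoxy-1,2,3,4-tetrahydronaphthalen-3-ol | COc1cc(cc(B2OC(C)(C)C(C)(C)O2)c1OCc1ccccc1)[C@H]1c2cc(OCc3ccccc3)c(OC)cc2C[C@@](O)(CO)[C@@H]1CO | intermediate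
22 | ring C allyl ether of 23 (5,5′-biaryl; ring C with the (2S,3S)-triol chain, ring D O-benzyl with the (1S,2S,3S)-tetralin) | COc1cc(cc(-c2cc(C[C@@H](CO)[C@](O)(CO)Cc3ccc(OC)c(OCc4ccccc4)c3)cc(OC)c2OCC=C)c1OCc1ccccc1)[C@H]1c2cc(OCc3ccccc3)c(OC)cc2C[C@@](O)(CO)[C@@H]1CO | intermediate
23 | key-step precursor: 5,5′-biaryl with free ring C phenol, acyclic (2S,3S)-triol on ring C, O-benzyl ring D bearing the (1S,2S,3S)-tetralin, rings A and E O-benzylated | COc1cc(cc(-c2cc(C[C@@H](CO)[C@](O)(CO)Cc3ccc(OC)c(OCc4ccccc4)c3)cc(OC)c2O)c1OCc1ccccc1)[C@H]1c2cc(OCc3ccccc3)c(OC)cc2C[C@@](O)(CO)[C@@H]1CO | intermediate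
24 | para-quinone methide of 23 (ring C as cyclohexa-2,5-dienone with exocyclic C=C to C2) | COc1cc(cc(C2=CC(=C[C@@H](CO)[C@](O)(CO)Cc3ccc(OC)c(OCc4ccccc4)c3)C=C(OC)C2=O)c1OCc1ccccc1)[C@H]1c2cc(OCc3ccccc3)c(OC)cc2C[C@@](O)(CO)[C@@H]1CO | intermediate
25 | tri-O-benzyl ether of 26 (benzyl on the ring A, ring D and ring E phenols; (2S,3R,4S)-tetrahydrofuran closed) | COc1cc(cc(-c2cc([C@H]3OC[C@](O)(Cc4ccc(OC)c(OCc5ccccc5)c4)[C@@H]3CO)cc(OC)c2O)c1OCc1ccccc1)[C@H]1c2cc(OCc3ccccc3)c(OC)cc2C[C@@](O)(CO)[C@@H]1CO | intermediate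
26 | CNP0252244.1: (2S,3R,4S)-2-{2',6-dihydroxy-5'-[(1S,2S,3S)-3,7-dihydroxy-2,3-bis(hydroxymethyl)-6-methoxy-1,2,3,4-tetrahydronaphthalen-1-yl]-3',5-dimethoxybiphenyl-3-yl}-4-(3-hydroxy-4-methoxybenzyl)-3-(hydroxymethyl)tetrahydrofuran-4-ol | COc1ccc(C[C@@]2(O)CO[C@H](c3cc(OC)c(O)c(-c4cc([C@H]5c6cc(O)c(OC)cc6C[C@@](O)(CO)[C@@H]5CO)cc(OC)c4O)c3)[C@H]2CO)cc1O | target

**Step count and risks**

Total steps: 20. Longest linear sequence: 16 steps (steps 1–6, 11–16, 17–20).

Step 19 (anodic cycloetherification). The oxidation may not funnel through loss of the C2 proton: the oxidised ring can be attacked at its ipso carbon by the C3 hydroxymethyl (spirocyclisation), phenoxyl radicals can couple, and the product phenol can be oxidised a second time at C2. The fallback sets out from 12 and closes the same O1–C2 bond on the small ring C fragment before the biaryl exists. Deallylation with Pd(PPh3)4 and morpholine gives bromophenol triol F1. One equivalent of DDQ in dioxane then abstracts hydride chemically and the methide closes to bromo-tetrahydrofuran F2. Suzuki coupling of F2 with boronate 21 (Pd(OAc)2, SPhos, K3PO4, dioxane/H2O) makes the biaryl bond last and returns to the route at 25.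

Step 14 (oxidation, then acid-induced tetralin closure). Residual DDQ may over-oxidise the product once a doubly benzylic C1–H stands para to a free phenol, and in acid the benzylic cation may be lost to elimination or intermolecular alkylation before ring E attacks. The fallback sets out from 17 and separates the redox event from the ionisation. DDQ alone is used and tetrahydrofuran 18 is isolated. Its phenol is benzylated (BnBr, K2CO3, DMF) to benzyl ether F3, which can no longer be oxidised to a methide. BF3·OEt2 in CH2Cl2 at low temperature then ionises the benzylic C2–O1 bond and ring E closes the tetralin in a Friedel–Crafts step, returning to the route at 20.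

Step 8 (dioxolanone enolate alkylation; the same operation recurs in step 11). The enolate may fragment with loss of pivalaldehyde before it is alkylated, or facial selectivity may erode next to the carboxylate-bearing stereocentre. The fallback sets out from 8 and moves the alkylation to a lactone alkoxide–enolate. BH3·SMe2 reduces the free acid selectively and TsOH lactonises the hydroxy dioxolanone with loss of pivalaldehyde to hydroxy lactone F4. Its dilithium alkoxide–enolate (LiN(SiMe3)2, THF, −78 °C) is benzylated with 10 anti to the C4 benzyl group to give α-hydroxy dibenzyl lactone F5. LiAlH4 reduction of F5 returns to the route at 12.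

**Further compounds**

F1 | step 19 | (2S,3S)-2-[3-(benzyloxy)-4-methoxybenzyl]-3-(3-bromo-4-hydroxy-5-methoxybenzyl)butane-1,2,4-triol | COc1cc(C[C@@H](CO)[C@](O)(CO)Cc2ccc(OC)c(OCc3ccccc3)c2)cc(Br)c1O
F2 | step 19 | (2S,3R,4S)-4-[3-(benzyloxy)-4-methoxybenzyl]-2-(3-bromo-4-hydroxy-5-methoxyphenyl)-3-(hydroxymethyl)tetrahydrofuran-4-ol | COc1cc([C@H]2OC[C@](O)(Cc3ccc(OC)c(OCc4ccccc4)c3)[C@@H]2CO)cc(Br)c1O
F3 | step 14 | (2S,3R,4S)-4-[4-(benzyloxy)-3-methoxybenzyl]-2-[4-(benzyloxy)-3-bromo-5-methoxyphenyl]-3-(hydroxymethyl)tetrahydrofuran-4-ol | COc1cc([C@H]2OC[C@](O)(Cc3ccc(OCc4ccccc4)c(OC)c3)[C@@H]2CO)cc(Br)c1OCc1ccccc1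
F4 | step 8 | (3S,4S)-4-[4-(allyloxy)-3-bromo-5-methoxybenzyl]-3-hydroxydihydrofuran-2(3H)-one | COc1cc(C[C@H]2COC(=O)[C@H]2O)cc(Br)c1OCC=C
F5 | step 8 | (3S,4S)-4-[4-(allyloxy)-3-bromo-5-methoxybenzyl]-3-[3-(benzyloxy)-4-methoxybenzyl]-3-hydroxydihydrofuran-2(3H)-one | COc1cc(C[C@H]2COC(=O)[C@]2(O)Cc3ccc(OC)c(OCc4ccccc4)c3)cc(Br)c1OCC=C
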